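**Strategy.** Drimane numbering is used: ring A = C1–C5/C10, ring B = C5–C10, C11 = carboxyl on C9, C12 = formyl on C8. Ring A is cut at C1–C2 and C3–C4, which reveals (R)-carvone as ring B with C12 and the C4 unit (isopropenyl) in place; C10 receives methyl and formyl (C1). The key step exploits the gem-dimethyl carbon C4: hydrogen-atom transfer from an iron hydride to the isopropenyl group gives the tertiary C4 radical, which adds to acrolein (C3–C4), and the derived enolate closes on the C1 aldehyde (C1–C2), so the trans-decalin forms in one operation. Surplus functionality is then excised and ring B oxidised.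

Key step: step 4

Remark on the chemistry: the target is made as the open hydroxy acid–aldehyde as drawn, on the assumption that the α-oriented, pseudoaxial carboxyl on C9 cannot easily reach C12 to form a lactol; (R)-carvone, acrolein and (2E,4E,6E)-octa-2,4,6-trienoic acid are taken as commercial.

Step 1
Reactants: 1 (R)-(−)-carvone
Product: 3 (5R)-2,6-dimethyl-5-(prop-1-en-2-yl)cyclohex-2-en-1-one (6-methylcarvone; both C6 epimers), via lithium dienolate 2 (not isolated)
Conditions: LiN(iPr)2 (LDA), THF, −78 °C; MeI, −78 °C to 0 °C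
Reagents that add atoms: iodomethane, CI
Why: Kinetic α′-deprotonation of the enone and SN2 methylation of the cross-conjugated enolate; the C6 configuration does not matter because step 2 enolises this centre again.

Step 2
Reactants: 3 6-methylcarvone
Product: 5 (5S,6R)-6-(hydroxymethyl)-2,6-dimethyl-5-(prop-1-en-2-yl)cyclohex-2-en-1-one, via lithium enolate 4 (not isolated)
Conditions: LiN(iPr)2 (LDA), THF, −78 °C; monomeric CH2O (from cracked paraformaldehyde), −78 °C; AcOH quench
Reagents that add atoms: formaldehyde, C=O
Why: Aldol addition of the tetrasubstituted enolate to formaldehyde, in which the electrophile should enter anti to the neighbouring isopropenyl group and so set quaternary C10 with CH2OH trans and CH3 cis to isopropenyl (the later trans ring fusion).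

Step 3
Reactants: 5 hydroxymethyl ketone
Product: 6 (1R,6S)-1,3-dimethyl-2-oxo-6-(prop-1-en-2-yl)cyclohex-3-ene-1-carbaldehyde
Conditions: Dess–Martin periodinane, CH2Cl2, 0 °C to rt
Reagents that add atoms: none
Why: Dess–Martin oxidation of the neopentyl primary alcohol under neutral conditions, which should spare the non-enolisable β-keto aldehyde from retro-Claisen cleavage.

Step 4
Reactants: 6 keto aldehyde; 7 acrolein (prop-2-enal)
Product: 9 2-formyl-1-hydroxy-11-nordrim-7-en-9-one (trans-decalin, 5α-H, 10β-CH3; mixture at C1 and C2), via aldehyde enolate 8 (not isolated)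
Conditions: Fe(acac)3 (30 mol %), PhSiH3 (2.5 equiv), 7 (3 equiv), EtOH/ethylene glycol, 0 °C to rt
Reagents that add atoms: none
Why: The iron hydride formed from Fe(acac)3 and PhSiH3 transfers a hydrogen atom to the CH2 terminus of the isopropenyl group, the tertiary C4 radical adds to the β-carbon of acrolein (C3–C4 bond), divalent iron reduces the α-formyl radical to enolate 8 (bound to trivalent iron), and 8 adds to the neopentyl aldehyde on C10 (C1–C2 bond), after which ethanol protonates the aldolate and the silane regenerates the hydride. The closest known reaction type is the iron-hydride (MHAT) initiated radical–polar crossover annulation, a reductive Giese addition of an alkene to an enal that ends in an intramolecular aldol addition. Ring A closes by a 6-(enolexo)-exo-trig aldol addition that follows the intermolecular radical addition. No permanent stereocentre is created: the trans ring fusion follows from the trans C1/C4 substituents already fixed at C10 and C5 of 6, C4 becomes the non-stereogenic gem-dimethyl carbon, and the new centres C1 and C2 are erased in steps 5 and 6, so every diastereomer converges. The step needs hydrogen-atom transfer to the electron-rich 1,1-disubstituted alkene and not to the electron-poor enone, Giese trapping faster than reduction of the radical or 1,5-hydrogen transfer from the formyl group (excess acrolein), and aldol closure on the aldehyde, which is far more electrophilic than the conjugated, hindered C9 ketone and is the only acceptor that gives a fused six-membered ring.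

Step 5
Reactants: 9 aldol
Product: 11 2-formyl-11-nordrima-1,7-dien-9-one, via mesylate 10 (not isolated)
Conditions: MsCl, Et3N, CH2Cl2, 0 °C to rt
Reagents that add atoms: none
Why: Mesylation of the C1 hydroxyl and E1cB elimination through the aldehyde enolate (aldol condensation type) should give the same conjugated enal from every C1/C2 diastereomer of 9.

Step 6
Reactants: 11 enal
Product: 12 11-nordrima-1,7-dien-9-one
Conditions: RhCl(PPh3)3 (1.1 equiv), PhCN, 130 °C
Reagents that add atoms: none
Why: Tsuji–Wilkinson decarbonylation (formyl C–H oxidative addition to monovalent rhodium, CO extrusion, reductive elimination) removes the surplus formyl carbon from C2 and leaves a ring A alkene whose exact position is irrelevant because step 7 saturates it.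

Step 7
Reactants: 12 dienone
Product: 13 11-nordrim-7-en-9-one, (4aS,8aS)-2,5,5,8a-tetramethyl-4a,5,6,7,8,8a-hexahydronaphthalen-1(4H)-one
Conditions: H2 (1 atm), RhCl(PPh3)3 (10 mol %), benzene, rt
Reagents that add atoms: none
Why: Homogeneous hydrogenation with RhCl(PPh3)3 should reduce the unconjugated disubstituted ring A alkene and leave the trisubstituted, conjugated C7=C8 enone double bond.

Step 8
Reactants: 13 enone
Product: 14 9α-(1-methoxyvinyl)-11-nordrim-7-en-9β-ol
Conditions: methyl vinyl ether, t-BuLi, THF, −78 °C to 0 °C; then 13, −78 °C; H2O quench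
Reagents that add atoms: 1-methoxyvinyllithium (from methyl vinyl ether and t-BuLi), [Li]C(=C)OC
Why: 1,2-Addition of the hard α-alkoxyvinyllithium (acyl anion equivalent) to the enone carbonyl from the α face, anti to the axial C10 methyl group, should set C9 with OH β and the future carboxyl carbon C11 α.

Step 9
Reactants: 14 enol ether carbinol
Product: 15 methyl 9β-hydroxydrim-7-en-11-oate (CO2Me 9α)
Conditions: O3 (1 equiv, indicator dye), CH2Cl2/MeOH, −78 °C; Me2S
Reagents that add atoms: ozone, [O-][O+]=O
Why: Ozonolysis of the electron-rich enol ether, which should react well before the hindered trisubstituted C7=C8 alkene, cleaves the C=CH2 bond and gives the methyl ester directly.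

Step 10
Reactants: 15 hydroxy ester
Product: 16 methyl 9β-hydroxy-6-oxodrim-7-en-11-oate
Conditions: Rh2(cap)4 (1 mol %; cap = caprolactamate, C6H10NO), t-BuOOH (5 equiv), K2CO3 (cat.), CH2Cl2, rt
Reagents that add atoms: tert-butyl hydroperoxide, CC(C)(C)OO
Why: Radical allylic C–H oxidation by tert-butylperoxyl radicals, established for cyclic trisubstituted alkenes, should convert the ring allylic methylene C6 into the enone carbonyl and tolerate the free tertiary alcohol.

Step 11
Reactants: 16 enone ester
Product: 17 methyl 9β-hydroxy-6,12-dioxodrim-7-en-11-oate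
Conditions: SeO2 (2 equiv), wet 1,4-dioxane, 90 °C
Reagents that add atoms: selenium dioxide, O=[Se]=O
Why: Riley-type oxidation at the vinylogous (γ) methyl group C12 of the β-methyl enone, reached through its dienol, should give the 12-aldehyde.

Step 12
Reactants: 17 keto aldehyde
Product: 18 methyl 6β,9β,12-trihydroxydrim-7-en-11-oate
Conditions: NaBH4, CeCl3·7H2O, MeOH, −40 °C
Reagents that add atoms: none
Why: Luche (1,2-selective) reduction of aldehyde and ketone, in which hydride should reach C6 from the α face because the β face is blocked by the axial methyl groups on C4 and C10, setting the axial 6β-alcohol.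

Step 13
Reactants: 18 triol ester
Product: 19 methyl 6β,9β-dihydroxy-12-oxodrim-7-en-11-oate
Conditions: TEMPO (10 mol %), PhI(OAc)2 (1.2 equiv), CH2Cl2, rt
Reagents that add atoms: none
Why: Oxoammonium (TEMPO) oxidation is selective for the unhindered primary allylic alcohol C12 over the hindered axial secondary alcohol at C6 and the tertiary alcohol at C9, and stops at the aldehyde.

Step 14
Reactants: 19 hydroxy enal ester; 20 (2E,4E,6E)-octa-2,4,6-trienoic acid
Product: 22 methyl 6β-[(2E,4E,6E)-octa-2,4,6-trienoyloxy]-9β-hydroxy-12-oxodrim-7-en-11-oate, via mixed anhydride 21 (not isolated)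
Conditions: 20, 2,4,6-trichlorobenzoyl chloride, Et3N, THF, rt; then 19, DMAP (cat.), toluene, rt to 40 °C
Reagents that add atoms: none
Why: Yamaguchi esterification, in which the acylpyridinium ion from 21 acylates the only reactive hydroxyl (6β-OH) with retention at C6 while the tertiary C9 hydroxyl does not react.

Step 15
Reactants: 22 methyl ester
Product: 23 target, (1R,4R,4aS,8aS)-2-formyl-1-hydroxy-5,5,8a-trimethyl-4-[(2E,4E,6E)-octa-2,4,6-trienoyloxy]-1,4,4a,5,6,7,8,8a-octahydronaphthalene-1-carboxylic acid
Conditions: LiI (10 equiv), EtOAc, reflux, dark; 1 M HCl work-up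
Reagents that add atoms: none
Why: Nucleophilic dealkylation (SN2 attack of iodide on the O-methyl carbon) should cleave the hindered methyl ester without acyl attack, so the secondary trienoate, whose alkyl carbon is closed to SN2 attack, the enal and the tertiary alcohol should remain.

**Compound list**

1 | (R)-(−)-carvone, (5R)-2-methyl-5-(prop-1-en-2-yl)cyclohex-2-en-1-one | CC1=CC[C@@H](C(C)=C)CC1=O | starting material
2 | lithium dienolate of 1 (O–Li on C1, C1=C6 and C2=C3) | CC1=CC[C@@H](C(C)=C)C=C1O[Li] | intermediate (not isolated)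
3 | 6-methylcarvone, (5R)-2,6-dimethyl-5-(prop-1-en-2-yl)cyclohex-2-en-1-one, both C6 epimers | CC1=CC[C@@H](C(C)=C)C(C)C1=O | intermediate
4 | lithium enolate of 3 (tetrasubstituted C1=C6) | CC1=CC[C@@H](C(C)=C)C(C)=C1O[Li] | intermediate (not isolated)
5 | (5S,6R)-6-(hydroxymethyl)-2,6-dimethyl-5-(prop-1-en-2-yl)cyclohex-2-en-1-one (CH2OH trans, CH3 cis to isopropenyl) | CC1=CC[C@@H](C(C)=C)[C@](C)(CO)C1=O | intermediate
6 | (1R,6S)-1,3-dimethyl-2-oxo-6-(prop-1-en-2-yl)cyclohex-3-ene-1-carbaldehyde | CC1=CC[C@@H](C(C)=C)[C@](C)(C=O)C1=O | intermediate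
7 | acrolein (prop-2-enal) | C=CC=O | starting material
8 | aldehyde enolate of the Giese adduct (bound to trivalent iron, drawn as the free anion) | CC1=CC[C@@H](C(C)(C)CC=C[O-])[C@](C)(C=O)C1=O | intermediate (not isolated)
9 | 2-formyl-1-hydroxy-11-nordrim-7-en-9-one, trans-decalin with 5α-H and 10β-CH3, mixture at C1 and C2 | C1C=C(C)C(=O)[C@@]2(C)C(O)C(C=O)CC(C)(C)[C@H]12 | intermediate
10 | C1 mesylate of 9 | C1C=C(C)C(=O)[C@@]2(C)C(OS(C)(=O)=O)C(C=O)CC(C)(C)[C@H]12 | intermediate (not isolated)
11 | 2-formyl-11-nordrima-1,7-dien-9-one | C1C=C(C)C(=O)[C@@]2(C)C=C(C=O)CC(C)(C)[C@H]12 | intermediate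
12 | 11-nordrima-1,7-dien-9-one | C1C=C(C)C(=O)[C@@]2(C)C=CCC(C)(C)[C@H]12 | intermediate
13 | 11-nordrim-7-en-9-one, (4aS,8aS)-2,5,5,8a-tetramethyl-4a,5,6,7,8,8a-hexahydronaphthalen-1(4H)-one | C1C=C(C)C(=O)[C@@]2(C)CCCC(C)(C)[C@H]12 | intermediate
14 | 9α-(1-methoxyvinyl)-11-nordrim-7-en-9β-ol | C1C=C(C)[C@@](O)(C(OC)=C)[C@@]2(C)CCCC(C)(C)[C@H]12 | intermediate
15 | methyl 9β-hydroxydrim-7-en-11-oate (CO2Me 9α) | C1C=C(C)[C@@](O)(C(=O)OC)[C@@]2(C)CCCC(C)(C)[C@H]12 | intermediate
16 | methyl 9β-hydroxy-6-oxodrim-7-en-11-oate | O=C1C=C(C)[C@@](O)(C(=O)OC)[C@@]2(C)CCCC(C)(C)[C@H]12 | intermediate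
17 | methyl 9β-hydroxy-6,12-dioxodrim-7-en-11-oate | O=C1C=C(C=O)[C@@](O)(C(=O)OC)[C@@]2(C)CCCC(C)(C)[C@H]12 | intermediate
18 | methyl 6β,9β,12-trihydroxydrim-7-en-11-oate | O[C@@H]1C=C(CO)[C@@](O)(C(=O)OC)[C@@]2(C)CCCC(C)(C)[C@H]12 | intermediate
19 | methyl 6β,9β-dihydroxy-12-oxodrim-7-en-11-oate | O[C@@H]1C=C(C=O)[C@@](O)(C(=O)OC)[C@@]2(C)CCCC(C)(C)[C@H]12 | intermediate
20 | (2E,4E,6E)-octa-2,4,6-trienoic acid | C/C=C/C=C/C=C/C(=O)O | starting material
21 | (2E,4E,6E)-octa-2,4,6-trienoic 2,4,6-trichlorobenzoic anhydride | C/C=C/C=C/C=C/C(=O)OC(=O)c1c(Cl)cc(Cl)cc1Cl | intermediate (not isolated)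
22 | methyl 6β-[(2E,4E,6E)-octa-2,4,6-trienoyloxy]-9β-hydroxy-12-oxodrim-7-en-11-oate | C/C=C/C=C/C=C/C(=O)O[C@@H]1C=C(C=O)[C@@](O)(C(=O)OC)[C@@]2(C)CCCC(C)(C)[C@H]12 | intermediate
23 | 6β-[(2E,4E,6E)-octa-2,4,6-trienoyloxy]-9β-hydroxy-12-oxodrim-7-en-11-oic acid, (5S,6R,9R,10S) in drimane numbering | C/C=C/C=C/C=C/C(=O)O[C@@H]1C=C(C=O)[C@@](O)(C(=O)O)[C@@]2(C)CCCC(C)(C)[C@H]12 | target

**Step count.** Total: 15 steps. Longest linear sequence: 15 steps, from (R)-carvone to 23.

**Steps most likely to fail and fallbacks**

Step 4. The tertiary C4 radical may be quenched before the carbon–carbon bond forms (reduction by the hydride, or 1,5-hydrogen transfer from the formyl group followed by loss of CO). The enolate may also be protonated before it cyclises, and the β-keto aldehyde may lose its formyl group in the alcoholic medium. The fallback separates the two bond formations and sets out from 5. The same iron-hydride reductive coupling with acrolein (Fe(acac)3, PhSiH3, EtOH), now with no formyl group in the substrate, should form only the C3–C4 bond and give 4-[2-(hydroxymethyl)-2,4-dimethyl-3-oxocyclohex-4-en-1-yl]-4-methylpentanal F1. Dess–Martin oxidation should give 4-(2-formyl-2,4-dimethyl-3-oxocyclohex-4-en-1-yl)-4-methylpentanal F2. An amine-catalysed intramolecular aldol condensation (piperidinium acetate, toluene, 50 °C), in which only the pentanal chain can enolise, should then form C1–C2 and lead to enal 11, where the route is rejoined.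

Step 11. Enolisation towards C12 may be too slow, so that SeO2 oxidises elsewhere (the C5–H next to the ketone) or over-oxidises, and the electrophilic ene-dicarbonyl product may degrade. The fallback sets out from 15 and oxidises C12 before C6. Allylic hydroxylation of the trisubstituted alkene (SeO2 cat., t-BuOOH, CH2Cl2; ene reaction and [2,3]-shift at the methyl group on the more substituted alkene carbon) should give methyl 9β,12-dihydroxydrim-7-en-11-oate F3. Silylation (TBSCl, imidazole) should give methyl 12-(tert-butyldimethylsilyloxy)-9β-hydroxydrim-7-en-11-oate F4, and allylic oxidation as in step 10 its 6-oxo derivative F5. Luche reduction should give methyl 12-(tert-butyldimethylsilyloxy)-6β,9β-dihydroxydrim-7-en-11-oate F6, and Bu4NF should return triol 18.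

Step 15. The dealkylation may stall at temperatures the triene tolerates, or iodide may attack the enal or the allylic ester or scramble the triene geometry. The fallback frees the acid before the sensitive groups are in place and sets out from 18. Hydrolysis of the methyl ester (KOSiMe3, THF, then acid) should give 6β,9β,12-trihydroxydrim-7-en-11-oic acid F7. The TEMPO/PhI(OAc)2 oxidation of step 13 should give 6β,9β-dihydroxy-12-oxodrim-7-en-11-oic acid F8. Acylation of the 6β-hydroxyl with mixed anhydride 21 (DMAP, toluene) should then give 23; the hindered C11 carboxylate can at most form a labile mixed anhydride, which the aqueous NaHCO3 work-up should cleave.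

**Further compounds**

F1 | step 4 | 4-[2-(hydroxymethyl)-2,4-dimethyl-3-oxocyclohex-4-en-1-yl]-4-methylpentanal (ring stereocentres as in 5) | CC1=CC[C@@H](C(C)(C)CCC=O)[C@](C)(CO)C1=O
F2 | step 4 | 4-(2-formyl-2,4-dimethyl-3-oxocyclohex-4-en-1-yl)-4-methylpentanal (ring stereocentres as in 6) | CC1=CC[C@@H](C(C)(C)CCC=O)[C@](C)(C=O)C1=O
F3 | step 11 | methyl 9β,12-dihydroxydrim-7-en-11-oate | C1C=C(CO)[C@@](O)(C(=O)OC)[C@@]2(C)CCCC(C)(C)[C@H]12
F4 | step 11 | methyl 12-(tert-butyldimethylsilyloxy)-9β-hydroxydrim-7-en-11-oate | C1C=C(CO[Si](C)(C)C(C)(C)C)[C@@](O)(C(=O)OC)[C@@]2(C)CCCC(C)(C)[C@H]12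
F5 | step 11 | methyl 12-(tert-butyldimethylsilyloxy)-9β-hydroxy-6-oxodrim-7-en-11-oate | O=C1C=C(CO[Si](C)(C)C(C)(C)C)[C@@](O)(C(=O)OC)[C@@]2(C)CCCC(C)(C)[C@H]12
F6 | step 11 | methyl 12-(tert-butyldimethylsilyloxy)-6β,9β-dihydroxydrim-7-en-11-oate | O[C@@H]1C=C(CO[Si](C)(C)C(C)(C)C)[C@@](O)(C(=O)OC)[C@@]2(C)CCCC(C)(C)[C@H]12
F7 | step 15 | 6β,9β,12-trihydroxydrim-7-en-11-oic acid | O[C@@H]1C=C(CO)[C@@](O)(C(=O)O)[C@@]2(C)CCCC(C)(C)[C@H]12
F8 | step 15 | 6β,9β-dihydroxy-12-oxodrim-7-en-11-oic acid | O[C@@H]1C=C(C=O)[C@@](O)(C(=O)O)[C@@]2(C)CCCC(C)(C)[C@H]12
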